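**The unit.** The reciprocal minute suits oak. Pace here means the share of the unused partner that reacts per minute, a pseudo-first-order view of the partner.

common to all: left-handed substrate 10 mM; right-handed substrate 10 mM; free catalyst 100 µM; impurity 48 µM

| run | partner | remark | time |
|---|---|---|---|
| oak | 8 mM | the very flask that is asked about, followed so far |  |
| larch | 4 mM | run made earlier |  |
| flask | 8.00 mM |  | 80 min |

| run | time / min | left-handed product / % | left-handed substrate / % |
|---|---|---|---|
| oak | 5.00 | 22.6 | 32.7 |
| oak | 12.0 | 26.6 | 30.8 |
| oak | 30.0 | 27.3 | 29.3 |
| oak | 60.0 | 26.3 | 29.9 |
| larch | 1.00 | 7.2 | 46.6 |
| larch | 2.00 | 8.2 | 43.8 |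
| larch | 3.00 | 9.4 | 43.9 |
| larch | 4.00 | 11.5 | 40.4 |

(each reading ± 1 percentage point)

- amber: at 80 min add partner, 100% of the amount charged, then wait 2.5 h
- grey: at 80 min add free catalyst, 100% of the amount charged, then wait 2.5 h
- ochre: change nothing and wait 2.5 h more
- teal: at 80 min take out 90% of the left-handed product then present, then wait 2.5 h

- free catalyst is single-handed; left-handed substrate and right-handed substrate are mirror images of each other, charged as a racemate, each of them at the stated concentration
- removed left-handed product is counted in
- additions bring no volume worth counting

- left-handed product, in percent of the left-handed substrate and right-handed substrate together first charged, at 80 min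
- which option adds most left-handed product ("none" when 2 percentage points or less is all one gets) (amber / grey / ochre / teal / none)
- left-handed product present, with what was taken out counted in, in percent of the left-handed substrate and right-handed substrate together first charged, after grey
- left-handed product present, with what was taken out counted in, in percent of the left-handed substrate and right-handed substrate together first charged, after ochre

**Two paces.** Left-handed product in oak reads near 26.8%, which, taking the partner as used, makes a share 0.670 of it left-handed product. Slope over product still to come gives a pace of 0.354 min⁻¹ in larch near 2.50 min. In oak near 8.50 min it gives 0.260 min⁻¹.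

**Two times.** I read the falling pace as working catalyst fading, and call the time in which it halves the catalyst half-life, 13.4 min. This is rough, since each reading scatters by 1 percentage point. Larch's early partner half-life is 1.96 min, shorter than that, so I expect oak's partner to go first. By 80 min I reckon a pace of 0.00651 min⁻¹, a partner half-life of 106 min, longer than the catalyst's. Partner added then, equal to the charge, is used by a share of about 12.6%, so I reckon amber gains about 3.4 points.

**The forecast.** It gives 26.8% now, amber as best, 27% after grey and 26.8% after ochre, holding that “new partner reacts through the background”. Its gain for amber is about 20 points, not my figure.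

**The result.** Oak gives 27.6%, and the best choice is none: amber adds 1.1 points, under the margin of 2 points.

    partner + catalyst intermediate A → free catalyst + left-handed product (k = 207 M⁻¹ s⁻¹)
    left-handed substrate ⇌ right-handed substrate (k = 0.00722 s⁻¹)
    free catalyst + right-handed substrate ⇌ catalyst intermediate B (K = 267 M⁻¹, k = 1720 M⁻¹ s⁻¹)
    free catalyst → spent catalyst B (k = 0.00465 s⁻¹)
    partner + catalyst intermediate B → free catalyst + right-handed product (k = 97.0 M⁻¹ s⁻¹)
    free catalyst + impurity → spent catalyst A (k = 2.25 × 10⁵ M⁻¹ s⁻¹)
    free catalyst + left-handed substrate ⇌ catalyst intermediate A (K = 354 M⁻¹, k = 1030 M⁻¹ s⁻¹)

In oak, catalyst intermediates A and B and free catalyst together stand at 5.07% of the catalyst charged at 40.0 min. The half-life carries that to 0.640% at 80.0 min, against a computed 0.478%.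

**Second flask.** For a neighbour of oak charged with 32 mM of partner, larch's early pace and the half-life reckon 6.86 natural-log units of partner use, above the 0.981 that consuming both substrates needs. Computed, each substrate in that neighbour stands at 0.479%, with 55.7% left-handed product.

Readings and results are simulated from invented constants; scatter was added.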